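The route rests on closing ring D, the carbocycle that carries the carbinol C1, the epoxide C2–C3 and the fully substituted C4, by making the C3–C4 bond. The precursor is a diaryl ketone (future C4) whose neighbouring ring position bears an enantioenriched allyl carbamate (C1–C2=C3). Lithiation at C1 and intramolecular homoaldol addition of the allyl terminus C3 to the ketone exploits the 1,4-relationship of the two oxygenated carbons C1 and C4 across ring D. In one operation it forms the quaternary carbinol, transfers the C1 configuration to C4 and leaves C1 as a masked ketone. Every other stereocentre is then relayed from C4, and the ketal is made by oxidation of the naphthalene.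

Key step: step 12

Remarks:
- Ring D (C1 carbinol, C2–C3 epoxide, C4 quaternary) is fused to the chlorohydroquinone ring B; C5 carries the ketal oxygen and C8 the free phenol.
- In the naphthalene unit, ring C carries C1′ (ketal carbon), C2′–C3′ (epoxide) and C4′ (ketone) and is fused to ring A.
- Compounds 1 and 6 are assumed to be commercial; Zn(CH=CH2)2 and NaHSO4·SiO2 are taken as stock reagents.
- In 26 and 27 the ketal carbon C1′ is an inconsequential mixture of epimers and is left undefined in the SMILES.

Step 1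
Reactants: 1 5,8-dimethoxy-3,4-dihydronaphthalen-1(2H)-one
Product: 2 5,8-dimethoxynaphthalen-1-ol
Conditions: Pd/C (10 wt% palladium on carbon), p-cymene, reflux
Reagents that add atoms: none
Why: Catalytic dehydrogenation of a 1-tetralone to the 1-naphthol should proceed by loss of H2 at high temperature.

Step 2
Reactants: 2 5,8-dimethoxynaphthalen-1-ol
Product: 3 4-bromo-5,8-dimethoxynaphthalen-1-ol
Conditions: NBS, MeCN, −20 °C
Reagents that add atoms: N-bromosuccinimide O=C1CCC(=O)N1Br
Why: Electrophilic aromatic bromination should occur para to the free naphthol OH, the most activated α-position.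

Step 3
Reactants: 3 4-bromo-5,8-dimethoxynaphthalen-1-ol
Product: 4 4-bromo-2-chloro-5,8-dimethoxynaphthalen-1-ol
Conditions: NCS, DMF, rt
Reagents that add atoms: N-chlorosuccinimide O=C1CCC(=O)N1Cl
Why: Electrophilic aromatic chlorination is directed by the phenol to C2, the only ortho or para site left open.

Step 4
Reactants: 4 4-bromo-2-chloro-5,8-dimethoxynaphthalen-1-ol
Product: 5 1-bromo-3-chloro-5,8-dimethoxy-4-(methoxymethoxy)naphthalene
Conditions: MOMCl, i-Pr2NEt, CH2Cl2, 0 °C to reflux
Reagents that add atoms: chloromethyl methyl ether COCCl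
Why: O-alkylation of the phenol gives a MOM ether that tolerates the organometallic, oxidative and basic steps that follow.

Step 5
Reactants: 6 2,5-dihydroxybenzaldehyde
Product: 7 2-hydroxy-5-(methoxymethoxy)benzaldehyde
Conditions: MOMCl (1.0 equiv), i-Pr2NEt, CH2Cl2, 0 °C
Reagents that add atoms: chloromethyl methyl ether COCCl
Why: Selective O-alkylation should take place at the 5-OH, because the 2-OH is hydrogen-bonded to the aldehyde and less nucleophilic.

Step 6
Reactants: 7 2-hydroxy-5-(methoxymethoxy)benzaldehyde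
Product: 8 3-chloro-2-hydroxy-5-(methoxymethoxy)benzaldehyde
Conditions: NCS, i-Pr2NH (10 mol%), CH2Cl2, 0 °C to rt
Reagents that add atoms: N-chlorosuccinimide O=C1CCC(=O)N1Cl
Why: Amine-mediated ortho-chlorination of the phenol should go to C3, its only free ortho or para position.

Step 7
Reactants: 8 3-chloro-2-hydroxy-5-(methoxymethoxy)benzaldehyde
Product: 9 3-chloro-2,5-bis(methoxymethoxy)benzaldehyde
Conditions: MOMCl, i-Pr2NEt, n-Bu4NI (cat.), CH2Cl2, reflux
Reagents that add atoms: chloromethyl methyl ether COCCl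
Why: O-alkylation of the remaining phenol gives a second MOM ether that also acts as a directing group in step 8.

Step 8
Reactants: 9 3-chloro-2,5-bis(methoxymethoxy)benzaldehyde
Product: 12 methyl 4-chloro-2-formyl-3,6-bis(methoxymethoxy)benzoate, via lithium amino alkoxide 10 (not isolated), via ortho-lithiated amino alkoxide 11 (not isolated)
Conditions: LiN(Me)CH2CH2NMe2 (from the amine and n-BuLi), THF, −20 °C; n-BuLi, −20 °C; ClCO2Me, −78 °C to rt; aqueous NH4Cl
Reagents that add atoms: methyl chloroformate COC(=O)Cl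
Why: Directed ortho-lithiation of the in situ α-amino alkoxide should occur at C6, the one site flanked by both the chelating amino alkoxide and an OMOM group, and acylation followed by hydrolytic release of the aldehyde gives the formyl ester.

Step 9
Reactants: 12 methyl 4-chloro-2-formyl-3,6-bis(methoxymethoxy)benzoate
Product: 14 (3R)-5-chloro-4,7-bis(methoxymethoxy)-3-vinylisobenzofuran-1(3H)-one, via zinc alkoxide 13 (not isolated)
Conditions: Zn(CH=CH2)2, (+)-3-exo-morpholinoisoborneol (10 mol%), toluene, 0 °C to rt; aqueous NH4Cl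
Reagents that add atoms: divinylzinc C=C[Zn]C=C
Why: Amino-alcohol-catalysed enantioselective 1,2-addition of the vinylzinc reagent to the aldehyde (ligand enantiomer chosen for Re-face delivery, as established for aryl aldehydes) sets the (R)-carbinol, which lactonises onto the neighbouring ester.

Step 10
Reactants: 5 1-bromo-3-chloro-5,8-dimethoxy-4-(methoxymethoxy)naphthalene; 14 (3R)-5-chloro-4,7-bis(methoxymethoxy)-3-vinylisobenzofuran-1(3H)-one
Product: 17 [3-chloro-5,8-dimethoxy-4-(methoxymethoxy)naphthalen-1-yl]{4-chloro-2-[(1R)-1-hydroxyprop-2-en-1-yl]-3,6-bis(methoxymethoxy)phenyl}methanone, via aryllithium 15 (not isolated), via arylcerium dichloride 16 (not isolated)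
Conditions: n-BuLi, THF, −78 °C; CeCl3, −78 °C; then 14, −78 to −40 °C; aqueous NH4Cl
Reagents that add atoms: none
Why: Bromine–lithium exchange and transmetalation give a weakly basic arylcerium that should add once to the lactone carbonyl without deprotonating the acidic C3–H, so the stereocentre survives and the lactol opens to the hydroxy ketone (in equilibrium with its cyclic hemiketal).

Step 11
Reactants: 17 [3-chloro-5,8-dimethoxy-4-(methoxymethoxy)naphthalen-1-yl]{4-chloro-2-[(1R)-1-hydroxyprop-2-en-1-yl]-3,6-bis(methoxymethoxy)phenyl}methanone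
Product: 19 (1R)-1-{3-chloro-6-[3-chloro-5,8-dimethoxy-4-(methoxymethoxy)-1-naphthoyl]-2,5-bis(methoxymethoxy)phenyl}prop-2-en-1-yl N,N-diisopropylcarbamate, via sodium alkoxide 18 (not isolated)
Conditions: NaH, THF, 0 °C; i-Pr2NCOCl, 0 °C to rt
Reagents that add atoms: N,N-diisopropylcarbamoyl chloride CC(C)N(C(C)C)C(Cl)=O
Why: O-carbamoylation of the secondary alkoxide of the open hydroxy-ketone form leaves the C–O bond of the stereocentre untouched, so the (R) configuration is retained.

Step 12
Reactants: 19 (1R)-1-{3-chloro-6-[3-chloro-5,8-dimethoxy-4-(methoxymethoxy)-1-naphthoyl]-2,5-bis(methoxymethoxy)phenyl}prop-2-en-1-yl N,N-diisopropylcarbamate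
Product: 21 (4S)-7-chloro-4-[3-chloro-5,8-dimethoxy-4-(methoxymethoxy)naphthalen-1-yl]-4-hydroxy-5,8-bis(methoxymethoxy)-3,4-dihydronaphthalen-1-yl N,N-diisopropylcarbamate, via lithiated carbamate 20 (not isolated)
Conditions: Li-TMP (lithium 2,2,6,6-tetramethylpiperidide, from the amine and n-BuLi), THF, −78 °C; aqueous NH4Cl at −78 °C
Reagents that add atoms: none
Why: Proposed new method: Li-TMP removes the C1 hydrogen, which is benzylic, allylic and α to the carbamate, with the carbamate carbonyl holding lithium on the face the hydrogen left (retentive, dipole-stabilised lithiation), and the allyllithium 20 adds through its γ-carbon C3 to the neighbouring diaryl ketone, since α-attack would demand a four-membered ring. The closest known reaction is the homoaldol addition of metalated secondary allyl carbamates to ketones (Hoppe homoaldol reaction), which passes through a closed six-membered transition state with the metal bridging the carbanionic carbon and the carbonyl oxygen; its intramolecular variant with the tether on the metal-bearing carbon has not been shown. Ring D closes 6-exo-trig at the carbonyl with all three allyl carbons inside the ring, through a boat-shaped, lithium-bridged array in which the C3–C4 bond forms as the C1=C2 enol carbamate is released. The one new stereocentre, C4, is set by that bridge: the ketone oxygen is delivered to the ring face from which the C1 hydrogen was taken, so (R)-C1 should be translated into (S)-C4 while C1 becomes trigonal. The step needs site-selective deprotonation at C1 (not at the aryl C–H between Cl and OMOM) and no attack of the base on the ketone, which the lithium-directing carbamate and the hindered, hydride-free amide secure, and it needs a bridged rather than an open transition state, which lithium–carbonyl coordination within the short tether favours. Protonation at −78 °C forestalls retro-addition of the congested tertiary alkoxide.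

Step 13
Reactants: 21 (4S)-7-chloro-4-[3-chloro-5,8-dimethoxy-4-(methoxymethoxy)naphthalen-1-yl]-4-hydroxy-5,8-bis(methoxymethoxy)-3,4-dihydronaphthalen-1-yl N,N-diisopropylcarbamate
Product: 23 (4S)-7-chloro-4-[3-chloro-5,8-dimethoxy-4-(methoxymethoxy)naphthalen-1-yl]-4-hydroxy-5,8-bis(methoxymethoxy)naphthalen-1(4H)-one, via dilithium enolate 22 (not isolated)
Conditions: MeLi (3.5 equiv), THF, −78 to 0 °C; then PhS(Cl)=N-t-Bu, −78 °C; aqueous NH4Cl
Reagents that add atoms: none
Why: MeLi cleaves the enol carbamate by acyl transfer to give the lithium enolate, which is dehydrogenated in the same flask by sulfinimidoylation and syn-elimination (one-pot enolate dehydrogenation), the basic medium avoiding acid-induced dehydration of the γ-hydroxy ketone to a naphthol.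

Step 14
Reactants: 23 (4S)-7-chloro-4-[3-chloro-5,8-dimethoxy-4-(methoxymethoxy)naphthalen-1-yl]-4-hydroxy-5,8-bis(methoxymethoxy)naphthalen-1(4H)-one
Product: 24 (2S,3R,4S)-7-chloro-4-[3-chloro-5,8-dimethoxy-4-(methoxymethoxy)naphthalen-1-yl]-2,3-epoxy-4-hydroxy-5,8-bis(methoxymethoxy)-2,3-dihydronaphthalen-1(4H)-one
Conditions: t-BuOOH (in decane), DBU, CH2Cl2, 0 °C
Reagents that add atoms: tert-butyl hydroperoxide CC(C)(C)OO
Why: In this Weitz–Scheffer epoxidation the peroxide anion should add to C3 on the face of the C4 hydroxyl (hydrogen-bond delivery) and away from the bulky naphthyl group, so the epoxide is cis to the C4–O bond.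

Step 15
Reactants: 24 (2S,3R,4S)-7-chloro-4-[3-chloro-5,8-dimethoxy-4-(methoxymethoxy)naphthalen-1-yl]-2,3-epoxy-4-hydroxy-5,8-bis(methoxymethoxy)-2,3-dihydronaphthalen-1(4H)-one
Product: 25 (1S,2R,3R,4S)-7-chloro-4-[3-chloro-5,8-dimethoxy-4-(methoxymethoxy)naphthalen-1-yl]-2,3-epoxy-5,8-bis(methoxymethoxy)-1,2,3,4-tetrahydronaphthalene-1,4-diol
Conditions: NaBH4, MeOH/CH2Cl2, −40 °C
Reagents that add atoms: none
Why: In this 1,2-reduction hydride should approach C1 from the face of the epoxide oxygen, opposite to the pseudo-axial naphthyl group on C4, which places the new C1–OH trans to the epoxide.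

Step 16
Reactants: 25 (1S,2R,3R,4S)-7-chloro-4-[3-chloro-5,8-dimethoxy-4-(methoxymethoxy)naphthalen-1-yl]-2,3-epoxy-5,8-bis(methoxymethoxy)-1,2,3,4-tetrahydronaphthalene-1,4-diol
Product: 26 quinone bisketal in which C1′ carries OMe and the C4 oxygen of ring D (five-membered cyclic ketal) and C4′ is a dimethyl ketal
Conditions: constant-current electrolysis, Pt anode, Pt cathode, LiClO4, 2,6-lutidine, MeOH, 0 °C, undivided cell
Reagents that add atoms: methanol CO
Why: Anodic two-electron oxidation of the 1,4-dimethoxynaphthalene, the most electron-rich ring, should give the quinone bisketal with capture at C1′ by the peri-positioned C4 hydroxyl and at C4′ by methanol, the configuration at C1′ being irrelevant because that centre is re-ionised in step 17.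

Step 17
Reactants: 26 quinone bisketal in which C1′ carries OMe and the C4 oxygen of ring D (five-membered cyclic ketal) and C4′ is a dimethyl ketal
Product: 28 bicyclic ketal enone that is the target lacking only the ring C epoxide (C2′=C3′ alkene), via phenolic methyl ketal 27 (not isolated)
Conditions: NaHSO4·SiO2, moist CH2Cl2, rt; then 4 Å molecular sieves
Reagents that add atoms: water O
Why: Acid catalysis hydrolyses the dimethyl ketal at C4′, cleaves the three aryl MOM ethers and lets the freed C5 phenol displace methanol at C1′ through the cyclic oxocarbenium ion (transketalisation, six-membered ring closure), C1′ being forced into the only configuration that the C4-anchored bridge allows.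

Step 18
Reactants: 28 bicyclic ketal enone that is the target lacking only the ring C epoxide (C2′=C3′ alkene)
Product: 29 target (CNP0289684.3)
Conditions: t-BuOOH (in decane), DBU, CH2Cl2, 0 °C
Reagents that add atoms: tert-butyl hydroperoxide CC(C)(C)OO
Why: Weitz–Scheffer epoxidation of the remaining enone should occur on its convex face, anti to the axial aryloxy oxygen on C1′ that leads to ring B, which gives the epoxide on the side of the C1′–O–C4 bridge as in the target.

Compound list
1 | 5,8-dimethoxy-3,4-dihydronaphthalen-1(2H)-one | O=C1CCCc2c(OC)ccc(OC)c12 | starting material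
2 | 5,8-dimethoxynaphthalen-1-ol | Oc1cccc2c(OC)ccc(OC)c12 | intermediate
3 | 4-bromo-5,8-dimethoxynaphthalen-1-ol | Oc1ccc(Br)c2c(OC)ccc(OC)c12 | intermediate
4 | 4-bromo-2-chloro-5,8-dimethoxynaphthalen-1-ol | Oc1c(Cl)cc(Br)c2c(OC)ccc(OC)c12 | intermediate
5 | 1-bromo-3-chloro-5,8-dimethoxy-4-(methoxymethoxy)naphthalene | COCOc1c(Cl)cc(Br)c2c(OC)ccc(OC)c12 | intermediate
6 | 2,5-dihydroxybenzaldehyde | O=Cc1cc(O)ccc1O | starting material
7 | 2-hydroxy-5-(methoxymethoxy)benzaldehyde | O=Cc1cc(OCOC)ccc1O | intermediate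
8 | 3-chloro-2-hydroxy-5-(methoxymethoxy)benzaldehyde | O=Cc1cc(OCOC)cc(Cl)c1O | intermediate
9 | 3-chloro-2,5-bis(methoxymethoxy)benzaldehyde | O=Cc1cc(OCOC)cc(Cl)c1OCOC | intermediate
10 | lithium α-amino alkoxide from 9 and lithium N,N,N′-trimethylethylenediamide | [Li]OC(N(C)CCN(C)C)c1cc(OCOC)cc(Cl)c1OCOC | intermediate (not isolated)
11 | 6-lithio derivative of 10 | [Li]OC(N(C)CCN(C)C)c1c([Li])c(OCOC)cc(Cl)c1OCOC | intermediate (not isolated)
12 | methyl 4-chloro-2-formyl-3,6-bis(methoxymethoxy)benzoate | COC(=O)c1c(C=O)c(OCOC)c(Cl)cc1OCOC | intermediate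
13 | vinylzinc alkoxide of methyl 4-chloro-2-[(1R)-1-hydroxyprop-2-en-1-yl]-3,6-bis(methoxymethoxy)benzoate | C=C[C@@H](O[Zn]C=C)c1c(C(=O)OC)c(OCOC)cc(Cl)c1OCOC | intermediate (not isolated)
14 | (3R)-5-chloro-4,7-bis(methoxymethoxy)-3-vinylisobenzofuran-1(3H)-one | C=C[C@H]1OC(=O)c2c(OCOC)cc(Cl)c(OCOC)c12 | intermediate
15 | [3-chloro-5,8-dimethoxy-4-(methoxymethoxy)naphthalen-1-yl]lithium | [Li]c1cc(Cl)c(OCOC)c2c(OC)ccc(OC)c12 | intermediate (not isolated)
16 | dichloro[3-chloro-5,8-dimethoxy-4-(methoxymethoxy)naphthalen-1-yl]cerium | Cl[Ce](Cl)c1cc(Cl)c(OCOC)c2c(OC)ccc(OC)c12 | intermediate (not isolated)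
17 | [3-chloro-5,8-dimethoxy-4-(methoxymethoxy)naphthalen-1-yl]{4-chloro-2-[(1R)-1-hydroxyprop-2-en-1-yl]-3,6-bis(methoxymethoxy)phenyl}methanone | C=C[C@@H](O)c1c(OCOC)c(Cl)cc(OCOC)c1C(=O)c1cc(Cl)c(OCOC)c2c(OC)ccc(OC)c12 | intermediate
18 | sodium alkoxide of 17 | C=C[C@@H](O[Na])c1c(OCOC)c(Cl)cc(OCOC)c1C(=O)c1cc(Cl)c(OCOC)c2c(OC)ccc(OC)c12 | intermediate (not isolated)
19 | (1R)-1-{3-chloro-6-[3-chloro-5,8-dimethoxy-4-(methoxymethoxy)-1-naphthoyl]-2,5-bis(methoxymethoxy)phenyl}prop-2-en-1-yl N,N-diisopropylcarbamate | C=C[C@@H](OC(=O)N(C(C)C)C(C)C)c1c(OCOC)c(Cl)cc(OCOC)c1C(=O)c1cc(Cl)c(OCOC)c2c(OC)ccc(OC)c12 | intermediate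
20 | C1-lithiated carbamate from 19 (lithium on the face of the removed hydrogen) | C=C[C@@]([Li])(OC(=O)N(C(C)C)C(C)C)c1c(OCOC)c(Cl)cc(OCOC)c1C(=O)c1cc(Cl)c(OCOC)c2c(OC)ccc(OC)c12 | intermediate (not isolated)
21 | (4S)-7-chloro-4-[3-chloro-5,8-dimethoxy-4-(methoxymethoxy)naphthalen-1-yl]-4-hydroxy-5,8-bis(methoxymethoxy)-3,4-dihydronaphthalen-1-yl N,N-diisopropylcarbamate | CC(C)N(C(C)C)C(=O)OC1=CC[C@](O)(c2cc(Cl)c(OCOC)c3c(OC)ccc(OC)c23)c2c(OCOC)cc(Cl)c(OCOC)c12 | intermediate
22 | dilithium enolate alkoxide from 21 | [Li]OC1=CC[C@](O[Li])(c2cc(Cl)c(OCOC)c3c(OC)ccc(OC)c23)c2c(OCOC)cc(Cl)c(OCOC)c12 | intermediate (not isolated)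
23 | (4S)-7-chloro-4-[3-chloro-5,8-dimethoxy-4-(methoxymethoxy)naphthalen-1-yl]-4-hydroxy-5,8-bis(methoxymethoxy)naphthalen-1(4H)-one | O=C1C=C[C@](O)(c2cc(Cl)c(OCOC)c3c(OC)ccc(OC)c23)c2c(OCOC)cc(Cl)c(OCOC)c12 | intermediate
24 | (2S,3R,4S)-7-chloro-4-[3-chloro-5,8-dimethoxy-4-(methoxymethoxy)naphthalen-1-yl]-2,3-epoxy-4-hydroxy-5,8-bis(methoxymethoxy)-2,3-dihydronaphthalen-1(4H)-one (epoxide cis to the C4 hydroxyl) | O=C1[C@H]2O[C@H]2[C@](O)(c2cc(Cl)c(OCOC)c3c(OC)ccc(OC)c23)c2c(OCOC)cc(Cl)c(OCOC)c12 | intermediate
25 | (1S,2R,3R,4S)-7-chloro-4-[3-chloro-5,8-dimethoxy-4-(methoxymethoxy)naphthalen-1-yl]-2,3-epoxy-5,8-bis(methoxymethoxy)-1,2,3,4-tetrahydronaphthalene-1,4-diol (C1 hydroxyl trans to the epoxide) | O[C@@H]1[C@H]2O[C@H]2[C@](O)(c2cc(Cl)c(OCOC)c3c(OC)ccc(OC)c23)c2c(OCOC)cc(Cl)c(OCOC)c12 | intermediate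
26 | quinone bisketal: C1′ bears OMe and the C4 oxygen (five-membered cyclic ketal, epimers at C1′), C4′ is a dimethyl ketal, ring D as in 25 | O[C@@H]1[C@H]2O[C@H]2[C@@]3(OC4(OC)C=CC(OC)(OC)c5c(OCOC)c(Cl)cc3c45)c2c(OCOC)cc(Cl)c(OCOC)c12 | intermediate
27 | phenolic methyl ketal: 26 after loss of the three MOM groups and hydrolysis of the C4′ ketal to the ketone | O[C@@H]1[C@H]2O[C@H]2[C@@]3(OC4(OC)C=CC(=O)c5c(O)c(Cl)cc3c45)c2c(O)cc(Cl)c(O)c12 | intermediate (not isolated)
28 | bicyclic ketal enone: the target with a C2′=C3′ double bond in place of the ring C epoxide | O=C1c2c(O)c(Cl)cc3c2[C@@]2(Oc4cc(Cl)c(O)c5c4[C@]3(O2)[C@@H]2O[C@@H]2[C@H]5O)C=C1 | intermediate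
29 | target CNP0289684.3 (bis-epoxide, C1 alcohol trans to the ring D epoxide, both epoxides on the side of the bridging ketal oxygen) | O=C1c2c(O)c(Cl)cc3c2[C@@]2(Oc4cc(Cl)c(O)c5c4[C@]3(O2)[C@@H]2O[C@@H]2[C@H]5O)[C@@H]2O[C@H]12 | target

Total step count: 18. Longest linear sequence: 14 steps (6 to 29, steps 5–18); the naphthalene branch (steps 1–4) joins at step 10.

Steps most likely to fail

1. Step 12 (key step). The transfer of chirality may erode if the lithiated carbamate loses its configuration before it cyclises or if the addition runs through an open, non-bridged transition state. The anion may also be diverted by 1,2-carbamoyl migration or by retro-addition. Fallback with known chemistry, setting out from 17: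
   - Oxidation of the allylic alcohol with Dess–Martin periodinane should give the aryl vinyl ketone 1-{3-chloro-6-[3-chloro-5,8-dimethoxy-4-(methoxymethoxy)-1-naphthoyl]-2,5-bis(methoxymethoxy)phenyl}prop-2-en-1-one F1.
   - SmI2 in THF/t-BuOH at −78 °C (ketyl–olefin cyclisation, the diaryl ketyl adding to the enone β-carbon) should close the same C3–C4 bond and give the racemic 4-aryl-4-hydroxytetralone F2.
   - Enolate dehydrogenation (LiN(SiMe3)2, then PhS(Cl)=N-t-Bu, −78 °C) should give the racemic enone F3.
   - Separation of the enantiomers by preparative HPLC on a chiral stationary phase comes back to the route at 23.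

2. Step 16. The anodic oxidation may lose chemoselectivity between the two electron-rich rings, or over-oxidise, so that ring B is attacked or the bisketal degrades. Fallback setting out from 25:
   - Oxidative demethylation with (NH4)2Ce(NO3)6 (2.2 equiv) in MeCN–H2O at 0 °C should give the naphthoquinone F4, in equilibrium with the hemiketal formed by its C4 hydroxyl and the peri carbonyl C1′.
   - Treatment of F4 with NaHSO4·SiO2 in CH2Cl2 over 4 Å molecular sieves should remove the MOM groups and close the ketal by dehydrative capture of the C1′ hemiketal by the C5 phenol, coming back to the route at 28.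

3. Step 8. Site selectivity of the lithiation may be poor: metalation between Cl and OMOM would compete and lead on to aryne decomposition. Fallback setting out from 9:
   - Pd(OAc)2-catalysed ortho C–H bromination through a transient imine directing group (an anthranilic-acid-type amine, NBS, AcOH, 60 °C) has only one ortho C–H to attack and should give 2-bromo-5-chloro-3,6-bis(methoxymethoxy)benzaldehyde F5.
   - Methoxycarbonylation (Pd(OAc)2, 1,1′-bis(diphenylphosphino)ferrocene, CO, MeOH, Et3N, 70 °C) comes back to the route at 12.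

Further compounds
F1 | step 12 | 1-{3-chloro-6-[3-chloro-5,8-dimethoxy-4-(methoxymethoxy)-1-naphthoyl]-2,5-bis(methoxymethoxy)phenyl}prop-2-en-1-one | C=CC(=O)c1c(OCOC)c(Cl)cc(OCOC)c1C(=O)c1cc(Cl)c(OCOC)c2c(OC)ccc(OC)c12
F2 | step 12 | racemic 7-chloro-4-[3-chloro-5,8-dimethoxy-4-(methoxymethoxy)naphthalen-1-yl]-4-hydroxy-5,8-bis(methoxymethoxy)-3,4-dihydronaphthalen-1(2H)-one | O=C1CCC(O)(c2cc(Cl)c(OCOC)c3c(OC)ccc(OC)c23)c2c(OCOC)cc(Cl)c(OCOC)c12
F3 | step 12 | racemic 7-chloro-4-[3-chloro-5,8-dimethoxy-4-(methoxymethoxy)naphthalen-1-yl]-4-hydroxy-5,8-bis(methoxymethoxy)naphthalen-1(4H)-one (racemate of 23) | O=C1C=CC(O)(c2cc(Cl)c(OCOC)c3c(OC)ccc(OC)c23)c2c(OCOC)cc(Cl)c(OCOC)c12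
F4 | step 16 | naphthoquinone from 25: 6-chloro-5-(methoxymethoxy)-1,4-naphthoquinone carrying at C8 the (1S,2R,3R,4S)-epoxy diol ring D of 25 | O[C@@H]1[C@H]2O[C@H]2[C@](O)(c2cc(Cl)c(OCOC)c3C(=O)C=CC(=O)c23)c2c(OCOC)cc(Cl)c(OCOC)c12
F5 | step 8 | 2-bromo-5-chloro-3,6-bis(methoxymethoxy)benzaldehyde | O=Cc1c(Br)c(OCOC)cc(Cl)c1OCOC
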